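## Retrosynthetic overview
(Target oxolane numbering: O1, C2 = OCH2, C3 = aroyl carbon, C4 = CH2OH carbon, C5 = aryl carbon.)
1. The target comes from a cis-fused oxolane/γ-lactone whose lactone carbonyl is a traceless tether: saponification, loss of CO2 from the β-keto acid, equilibration of C3 to trans.
2. The oxolane comes from a (3+2) annulation of a donor–acceptor cyclopropane with formaldehyde: O–C5 forms with inversion (4,5-cis), then C2–C3 closes.
3. Key ring-forming step: enantioselective intramolecular cyclopropanation of a cinnamyl α-diazo-β-keto ester builds the cyclopropane and the γ-lactone together.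
4. The diazo ester comes from diazo transfer onto the cinnamyl β-keto ester, made by transesterification of two commercial pieces.
5. Ring order: cyclopropane + γ-lactone (together), then oxolane (cyclopropane consumed), then lactone opened.

Assumption: the cobalt catalyst in step 3 carries whichever enantiomer of the porphyrin ligand delivers the bicycle drawn.

## Route

Step 1
Reactants: 1 ethyl 3-oxo-3-(3,4,5-trimethoxyphenyl)propanoate; 2 (E)-3-(3,4-dimethoxyphenyl)prop-2-en-1-ol
Product: 3 (E)-3-(3,4-dimethoxyphenyl)prop-2-en-1-yl 3-oxo-3-(3,4,5-trimethoxyphenyl)propanoate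
Conditions: DMAP (0.3 equiv), toluene, reflux, EtOH removed over 4 Å MS
Reagents that add atoms: none
Why: DMAP-catalysed transesterification of a β-keto ester, pulled to completion by removing ethanol; no stereocentre is involved.

Step 2
Reactants: 3 (E)-3-(3,4-dimethoxyphenyl)prop-2-en-1-yl 3-oxo-3-(3,4,5-trimethoxyphenyl)propanoate
Product: 4 (E)-3-(3,4-dimethoxyphenyl)prop-2-en-1-yl 2-diazo-3-oxo-3-(3,4,5-trimethoxyphenyl)propanoate
Conditions: p-ABSA (1.2 equiv), Et3N, MeCN, 0 °C → rt
Reagents that add atoms: 4-acetamidobenzenesulfonyl azide (p-ABSA), CC(=O)Nc1ccc(cc1)S(=O)(=O)N=[N+]=[N-]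
Why: Regitz diazo transfer to the doubly activated methylene; no stereocentre is involved.

Step 3
Reactants: 4 (E)-3-(3,4-dimethoxyphenyl)prop-2-en-1-yl 2-diazo-3-oxo-3-(3,4,5-trimethoxyphenyl)propanoate
Product: 5 (1R,5S,6R)-6-(3,4-dimethoxyphenyl)-1-(3,4,5-trimethoxybenzoyl)-3-oxabicyclo[3.1.0]hexan-2-one (aryl exo, trans to C4H2)
Conditions: [Co(3,5-DitBu-ChenPhyrin)] (divalent cobalt complex of a D2-symmetric chiral amidoporphyrin, 2 mol%, the enantiomer that gives the (1R,5S,6R)-bicycle), toluene, 25–40 °C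
Reagents that add atoms: none
Why: Catalytic asymmetric intramolecular cyclopropanation (cobalt metalloradical catalysis) closes the cyclopropane and the γ-lactone together; the chiral porphyrin pocket chooses the alkene face and so fixes C1 and C5, while the E-alkene and the stepwise ring closure place the aryl group at C6 exo.

Step 4
Reactants: 5 (1R,5S,6R)-6-(3,4-dimethoxyphenyl)-1-(3,4,5-trimethoxybenzoyl)-3-oxabicyclo[3.1.0]hexan-2-one
Product: 6 (1S,5S,6S)-6-(3,4-dimethoxyphenyl)-1-(3,4,5-trimethoxybenzoyl)-3,7-dioxabicyclo[3.3.0]octan-2-one (cis-fused, aryl cis to C4H2)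
Conditions: CH2O (gas from cracked paraformaldehyde, ca. 5 equiv), AlCl3 (15 mol%), CH2Cl2, −40 → 0 °C
Reagents that add atoms: formaldehyde, C=O
Why: Proposed new method: the Lewis-acid-chelated keto-lactone polarises the C1–C6 bond, the formaldehyde oxygen attacks benzylic C6 from the rear (inversion, which puts the aryl group cis to the CH2O arm on the neighbouring carbon), and the carbanionic terminus closes onto the O-bound CH2 on the only face that gives a cis-fused bicycle; the closest known reaction type is the Lewis-acid (3+2) annulation of donor–acceptor cyclopropanes with aldehydes, stereospecific with inversion at the donor carbon, together with the use of formaldimine surrogates in the nitrogen series.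

Step 5
Reactants: 6 (1S,5S,6S)-6-(3,4-dimethoxyphenyl)-1-(3,4,5-trimethoxybenzoyl)-3,7-dioxabicyclo[3.3.0]octan-2-one
Product: 9 [(3R,4S,5S)-5-(3,4-dimethoxyphenyl)-4-(hydroxymethyl)oxolan-3-yl](3,4,5-trimethoxyphenyl)methanone, via hydroxy keto acid 7 (not isolated), via C3-epimeric ketone 8 (not isolated)
Conditions: LiOH·H2O (2.5 equiv), THF/H2O 3:1, 0 °C → rt; AcOH to pH 5, 50 °C; then DBU (0.3 equiv), THF, rt
Reagents that add atoms: none
Why: Saponification of the strained γ-lactone, decarboxylation of the resulting β-keto acid and base equilibration of the α-keto carbon give the ketone with the aroyl group trans to the hydroxymethyl group (thermodynamic control at C3), while C4 and C5 are untouched and ring opening by β-elimination is stereoelectronically disfavoured (reverse 5-endo-trig).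

## Compound list
1 | ethyl 3-oxo-3-(3,4,5-trimethoxyphenyl)propanoate | CCOC(=O)CC(=O)c1cc(OC)c(OC)c(OC)c1 | starting material
2 | (E)-3-(3,4-dimethoxyphenyl)prop-2-en-1-ol | COc1ccc(/C=C/CO)cc1OC | starting material
3 | (E)-3-(3,4-dimethoxyphenyl)prop-2-en-1-yl 3-oxo-3-(3,4,5-trimethoxyphenyl)propanoate | COc1ccc(/C=C/COC(=O)CC(=O)c2cc(OC)c(OC)c(OC)c2)cc1OC | intermediate
4 | (E)-3-(3,4-dimethoxyphenyl)prop-2-en-1-yl 2-diazo-3-oxo-3-(3,4,5-trimethoxyphenyl)propanoate | COc1ccc(/C=C/COC(=O)C(=[N+]=[N-])C(=O)c2cc(OC)c(OC)c(OC)c2)cc1OC | intermediate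
5 | (1R,5S,6R)-6-(3,4-dimethoxyphenyl)-1-(3,4,5-trimethoxybenzoyl)-3-oxabicyclo[3.1.0]hexan-2-one | O=C1OC[C@H]2[C@H](c3ccc(OC)c(OC)c3)[C@@]12C(=O)c1cc(OC)c(OC)c(OC)c1 | intermediate
6 | (1S,5S,6S)-6-(3,4-dimethoxyphenyl)-1-(3,4,5-trimethoxybenzoyl)-3,7-dioxabicyclo[3.3.0]octan-2-one | COc1ccc([C@H]2OC[C@@]3(C(=O)c4cc(OC)c(OC)c(OC)c4)C(=O)OC[C@@H]23)cc1OC | intermediate
7 | (3S,4S,5S)-5-(3,4-dimethoxyphenyl)-4-(hydroxymethyl)-3-(3,4,5-trimethoxybenzoyl)oxolane-3-carboxylic acid (lithium carboxylate until acidified) | COc1ccc([C@H]2OC[C@](C(=O)O)(C(=O)c3cc(OC)c(OC)c(OC)c3)[C@H]2CO)cc1OC | intermediate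
8 | [(3S,4S,5S)-5-(3,4-dimethoxyphenyl)-4-(hydroxymethyl)oxolan-3-yl](3,4,5-trimethoxyphenyl)methanone | COc1ccc([C@H]2OC[C@@H](C(=O)c3cc(OC)c(OC)c(OC)c3)[C@H]2CO)cc1OC | intermediate
9 | [(3R,4S,5S)-5-(3,4-dimethoxyphenyl)-4-(hydroxymethyl)oxolan-3-yl](3,4,5-trimethoxyphenyl)methanone | COc1ccc([C@H]2OC[C@H](C(=O)c3cc(OC)c(OC)c(OC)c3)[C@H]2CO)cc1OC | target

## Count and risks
Total steps: 5. Longest linear sequence: 5 steps (from 1 or 2).

**Step 4 (highest risk).** Formaldehyde is an untested partner. The electron-rich donor may ionise, which would lose the inversion and give the 4,5-trans series, or the cyclopropyl ketone may isomerise to a dihydrofuran. The fallback sets out from 5 and comes back at 9, bringing formaldehyde in as a tether instead of a free partner. Yb(OTf)3-catalysed hydration of 5 in THF/H2O (water as rear-side nucleophile, inversion at the benzylic carbon) gives (4S)-4-[(S)-(3,4-dimethoxyphenyl)(hydroxy)methyl]-3-(3,4,5-trimethoxybenzoyl)oxolan-2-one F2. LiOH, then AcOH at 50 °C, removes the lactone carbonyl as in step 5 and gives (3S,4S)-4-(3,4-dimethoxyphenyl)-4-hydroxy-3-(hydroxymethyl)-1-(3,4,5-trimethoxyphenyl)butan-1-one F3. CH2(OMe)2 with catalytic camphorsulfonic acid ties the 1,3-diol up as 2-[(4S,5S)-4-(3,4-dimethoxyphenyl)-1,3-dioxan-5-yl]-1-(3,4,5-trimethoxyphenyl)ethan-1-one F4. TiCl4/iPr2NEt in CH2Cl2 at −78 °C forms the titanium enolate and opens the formal at the less hindered primary oxygen. The enolate carbon then attacks the O-methylene cation left on the benzylic oxygen and closes the oxolane. DBU equilibrates C3 and the route is back at 9.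

**Step 3.** Enantioselectivity and yield are uncertain for an acceptor/acceptor diazo ester carrying a very electron-rich styrene. The fallback sets out from 3 and comes back at 5, with no diazo compound and no chiral catalyst. Mn(OAc)3·2H2O (2.2 equiv) and Cu(OAc)2·H2O (1 equiv) in AcOH at 70 °C oxidise the β-keto ester to its α-radical. This cyclises 5-exo, the benzylic radical is oxidised, and the cyclopropane closes. The product is 5 as a racemate, that is together with its mirror image (1S,5R,6S)-6-(3,4-dimethoxyphenyl)-1-(3,4,5-trimethoxybenzoyl)-3-oxabicyclo[3.1.0]hexan-2-one F1. Preparative chiral SFC separates the two and the route resumes at 5.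

**Step 5.** Hydroxide may attack the non-enolisable aryl ketone (retro-Claisen loss of the aroyl group) instead of the lactone. The fallback sets out from 6 and comes back at 8: it accepts that cleavage and puts the aryl ketone back at the end. NaOMe (1.1 equiv) in MeOH/THF at 0 °C cleaves 6 to methyl 3,4,5-trimethoxybenzoate and (1S,5S,6S)-6-(3,4-dimethoxyphenyl)-3,7-dioxabicyclo[3.3.0]octan-2-one F5. 3,4,5-Trimethoxyphenyllithium (from 5-bromo-1,2,3-trimethoxybenzene and n-BuLi, THF, −78 °C, 1.05 equiv) adds once to the lactone carbonyl. On work-up the lithium hemiketal opens to 8, which DBU converts to 9 as in step 5.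

## Further compounds
F1 | step 3 | (1S,5R,6S)-6-(3,4-dimethoxyphenyl)-1-(3,4,5-trimethoxybenzoyl)-3-oxabicyclo[3.1.0]hexan-2-one | O=C1OC[C@@H]2[C@@H](c3ccc(OC)c(OC)c3)[C@]12C(=O)c1cc(OC)c(OC)c(OC)c1
F2 | step 4 | (4S)-4-[(S)-(3,4-dimethoxyphenyl)(hydroxy)methyl]-3-(3,4,5-trimethoxybenzoyl)oxolan-2-one | COc1ccc([C@@H](O)[C@@H]2COC(=O)C2C(=O)c2cc(OC)c(OC)c(OC)c2)cc1OC
F3 | step 4 | (3S,4S)-4-(3,4-dimethoxyphenyl)-4-hydroxy-3-(hydroxymethyl)-1-(3,4,5-trimethoxyphenyl)butan-1-one | COc1ccc([C@@H](O)[C@H](CO)CC(=O)c2cc(OC)c(OC)c(OC)c2)cc1OC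
F4 | step 4 | 2-[(4S,5S)-4-(3,4-dimethoxyphenyl)-1,3-dioxan-5-yl]-1-(3,4,5-trimethoxyphenyl)ethan-1-one | COc1ccc([C@H]2OCOC[C@@H]2CC(=O)c2cc(OC)c(OC)c(OC)c2)cc1OC
F5 | step 5 | (1S,5S,6S)-6-(3,4-dimethoxyphenyl)-3,7-dioxabicyclo[3.3.0]octan-2-one | COc1ccc([C@H]2OC[C@H]3C(=O)OC[C@@H]23)cc1OC
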